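**Retrosynthetic overview**
- The target is a 3-aryloxycoumarin; the key disconnection is the C3–O bond, made by a new decarboxylative coupling of a coumarin-3-carboxylic acid (scopoletin core, 7-OH as MOM ether) with a phenol.
- The methyl 3-(2-hydroxyphenyl)propanoate arm is carried as a 3,4-dihydrocoumarin lactone, which masks both the ortho-phenol and the acid; methanol opens it in the last step while the MOM group falls off.
- The pyranone ring of the scopoletin half is formed first, by Knoevenagel condensation/lactonisation of a 4-O-MOM salicylaldehyde with Meldrum's acid; the phenol partner comes from hydrogenation of umbelliferone.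
- Order of ring events: coumarin ring formation, saturation of the umbelliferone pyranone (separate branch), C–O union of the two halves, opening of the saturated lactone.

Assumption: the target has no stereocentre and its only non-aromatic C=C is fixed in the lactone ring, so "single enantiomer" is read as the achiral constitution given; 1, 3 and 6 are taken as catalogue chemicals.

**Step 1**
Reactants: 1 2,4-dihydroxy-5-methoxybenzaldehyde
Product: 2 2-hydroxy-5-methoxy-4-(methoxymethoxy)benzaldehyde
Conditions: MOMCl (1.05 equiv), K2CO3 (1.1 equiv), acetone, 0 °C to rt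
Reagents that add atoms: chloromethyl methyl ether (MOMCl), COCCl
Why: Williamson-type O-alkylation (MOM ether formation) in which the 2-OH is locked in a hydrogen bond to the aldehyde and is the weaker acid, so the mild base alkylates only the 4-OH para to the formyl group.

**Step 2**
Reactants: 2 2-hydroxy-5-methoxy-4-(methoxymethoxy)benzaldehyde; 3 Meldrum's acid (2,2-dimethyl-1,3-dioxane-4,6-dione)
Product: 5 6-methoxy-7-(methoxymethoxy)-2-oxo-2H-chromene-3-carboxylic acid, via arylidene Meldrum's acid 4 (not isolated)
Conditions: piperidinium acetate (10 mol%), EtOH, rt then 60 °C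
Reagents that add atoms: none
Why: Knoevenagel condensation followed by lactonisation, in which the ortho-phenol attacks one acyl group of 4 and expels acetone, is the standard entry to coumarin-3-carboxylic acids, and the MOM ether is stable to the buffered amine salt.

**Step 3**
Reactants: 6 umbelliferone (7-hydroxy-2H-chromen-2-one)
Product: 7 7-hydroxychroman-2-one (7-hydroxy-3,4-dihydrocoumarin)
Conditions: H2 (3 bar), 10% Pd/C, AcOH, 50 °C
Reagents that add atoms: none
Why: Heterogeneous catalytic hydrogenation saturates the conjugated C3–C4 alkene of the pyranone while the benzene ring, the phenol and the lactone stay intact, and acetic acid as solvent prevents solvolytic ring opening.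

**Step 4**
Reactants: 5 6-methoxy-7-(methoxymethoxy)-2-oxo-2H-chromene-3-carboxylic acid; 7 7-hydroxychroman-2-one
Product: 8 6-methoxy-7-(methoxymethoxy)-3-[(2-oxochroman-7-yl)oxy]-2H-chromen-2-one
Conditions: Cu(OTf)2 (2.5 equiv), Li2CO3 (2.0 equiv), 7 (2.5 equiv), 4 Å MS, MeCN, 400 nm LEDs, 25 °C, Ar
Reagents that add atoms: none
Why: Proposed new method: the carboxylate of 5 binds divalent copper and 400 nm light triggers ligand-to-metal charge transfer, giving monovalent copper and an acyloxyl radical that loses CO2 to the coumarin-3-yl sigma radical; this radical is captured by the divalent copper aryloxide of 7 to give an alkenyl trivalent copper aryloxide, which forms the C3–O bond by reductive elimination, so the aryloxy group ends up exactly where the carboxyl group stood; the closest known reaction type is the copper ligand-to-metal-charge-transfer decarboxylative functionalisation of (hetero)aryl carboxylic acids (halogenation, borylation, hydroxylation) combined with Chan–Lam/Ullmann-type C–O reductive elimination, which to my knowledge has not been shown for an alkenyl (coumarin-3-) carboxylic acid with a phenol as the coupling partner.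

**Step 5**
Reactants: 8 6-methoxy-7-(methoxymethoxy)-3-[(2-oxochroman-7-yl)oxy]-2H-chromen-2-one
Product: 10 methyl 3-{2-hydroxy-4-[(7-hydroxy-6-methoxy-2-oxo-2H-chromen-3-yl)oxy]phenyl}propanoate, via MOM-free lactone 9 (not isolated)
Conditions: p-TsOH·H2O (0.2 equiv), MeOH, 50 °C
Reagents that add atoms: methanol, CO
Why: Acid-catalysed acetal exchange passes the MOM group to methanol (deprotection) and acid-catalysed transesterification (Fischer-type methanolysis) then opens only the saturated aryl-ester lactone, whose open methyl ester is strongly favoured in neat methanol, while the conjugated coumarin lactone and the aryl vinyl ether are inert; the acid is neutralised before concentration so the product does not re-lactonise.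

**Compound list**
1 | 2,4-dihydroxy-5-methoxybenzaldehyde | COc1cc(C=O)c(O)cc1O | starting material
2 | 2-hydroxy-5-methoxy-4-(methoxymethoxy)benzaldehyde | COCOc1cc(O)c(C=O)cc1OC | intermediate
3 | Meldrum's acid (2,2-dimethyl-1,3-dioxane-4,6-dione) | CC1(C)OC(=O)CC(=O)O1 | starting material
4 | 5-[2-hydroxy-5-methoxy-4-(methoxymethoxy)benzylidene]-2,2-dimethyl-1,3-dioxane-4,6-dione | COCOc1cc(O)c(C=C2C(=O)OC(C)(C)OC2=O)cc1OC | intermediate
5 | 6-methoxy-7-(methoxymethoxy)-2-oxo-2H-chromene-3-carboxylic acid | COCOc1cc2oc(=O)c(C(=O)O)cc2cc1OC | intermediate
6 | umbelliferone (7-hydroxy-2H-chromen-2-one) | O=c1ccc2ccc(O)cc2o1 | starting material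
7 | 7-hydroxychroman-2-one | O=C1CCc2ccc(O)cc2O1 | intermediate
8 | 6-methoxy-7-(methoxymethoxy)-3-[(2-oxochroman-7-yl)oxy]-2H-chromen-2-one | COCOc1cc2oc(=O)c(Oc3ccc4CCC(=O)Oc4c3)cc2cc1OC | intermediate
9 | 7-hydroxy-6-methoxy-3-[(2-oxochroman-7-yl)oxy]-2H-chromen-2-one | COc1cc2cc(Oc3ccc4CCC(=O)Oc4c3)c(=O)oc2cc1O | intermediate
10 | methyl 3-{2-hydroxy-4-[(7-hydroxy-6-methoxy-2-oxo-2H-chromen-3-yl)oxy]phenyl}propanoate | COC(=O)CCc1ccc(Oc2cc3cc(OC)c(O)cc3oc2=O)cc1O | target

**Step count and risks**

Total step count: 5. Longest linear sequence: 4 steps (1 → 2 → 5 → 8 → 10); step 3 is a one-step side branch.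

Steps most likely to fail:

First, step 4, the proposed new decarboxylative C–O coupling. The radical may be quenched to the C3–H coumarin (protodecarboxylation) or captured by carboxylate in place of aryloxide. The phenol 7 may be oxidised by divalent copper, the acyloxyl radical may abstract hydrogen from the MOM or benzylic CH2 groups, and the coumarin may photodimerise. The fallback uses known chemistry and puts the oxygen on carbon before the ring is made. It sets out from 7, which is O-alkylated with tert-butyl bromoacetate (K2CO3, acetone) to tert-butyl 2-[(2-oxochroman-7-yl)oxy]acetate F4. TFA in CH2Cl2 then gives 2-[(2-oxochroman-7-yl)oxy]acetic acid F5. This acid is esterified onto the phenol of aldehyde 2 with 2-chloro-1-methylpyridinium iodide and Et3N in CH2Cl2 to give 2-formyl-4-methoxy-5-(methoxymethoxy)phenyl 2-[(2-oxochroman-7-yl)oxy]acetate F6. Warming F6 with DBU in MeCN closes the pyranone by intramolecular Knoevenagel-type aldol condensation, the Perkin-type coumarin synthesis from an aryloxyacetic acid and a salicylaldehyde. The fallback comes back to the route at 8.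

Second, step 5, the one-pot deprotection and lactone methanolysis. The saturated lactone may open incompletely or re-close when the acidic solution is concentrated, and the two acid-driven events cannot be tuned separately. The fallback sets out from 8 and separates them with a change of mechanism. Aqueous acid without methanol (3 M HCl, THF, rt) removes only the MOM group, and the phenol lactone 9 is isolated. The saturated lactone is then opened by base-mediated transesterification (K2CO3, MeOH, 0 °C), which is driven by phenoxide formation and leaves the coumarin lactone closed because its 7-phenoxide deactivates it. A cold AcOH quench gives 10, where the fallback rejoins the route (new compounds: none F0).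

Third, step 1, the regioselective mono-protection. Some 2-O-alkylation or bis-alkylation would give mixtures that are tedious to separate. The fallback sets out from 1 and removes the selectivity question by making the pyranone ring before protection. Unprotected 1 is condensed with 3 (piperidinium acetate, EtOH) through 5-(2,4-dihydroxy-5-methoxybenzylidene)-2,2-dimethyl-1,3-dioxane-4,6-dione F1, which is not isolated, to 7-hydroxy-6-methoxy-2-oxo-2H-chromene-3-carboxylic acid F2, which has a single phenol. Exhaustive alkylation (MOMCl, iPr2NEt, CH2Cl2) gives methoxymethyl 6-methoxy-7-(methoxymethoxy)-2-oxo-2H-chromene-3-carboxylate F3. Selective saponification of the labile MOM ester (LiOH, THF/H2O, 0 °C, citric acid work-up) gives 5, where the fallback comes back to the route.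

**Further compounds**
F1 | step 1 | 5-(2,4-dihydroxy-5-methoxybenzylidene)-2,2-dimethyl-1,3-dioxane-4,6-dione | COc1cc(C=C2C(=O)OC(C)(C)OC2=O)c(O)cc1O
F2 | step 1 | 7-hydroxy-6-methoxy-2-oxo-2H-chromene-3-carboxylic acid | COc1cc2cc(C(=O)O)c(=O)oc2cc1O
F3 | step 1 | methoxymethyl 6-methoxy-7-(methoxymethoxy)-2-oxo-2H-chromene-3-carboxylate | COCOC(=O)c1cc2cc(OC)c(OCOC)cc2oc1=O
F4 | step 4 | tert-butyl 2-[(2-oxochroman-7-yl)oxy]acetate | CC(C)(C)OC(=O)COc1ccc2CCC(=O)Oc2c1
F5 | step 4 | 2-[(2-oxochroman-7-yl)oxy]acetic acid | OC(=O)COc1ccc2CCC(=O)Oc2c1
F6 | step 4 | 2-formyl-4-methoxy-5-(methoxymethoxy)phenyl 2-[(2-oxochroman-7-yl)oxy]acetate | COCOc1cc(OC(=O)COc2ccc3CCC(=O)Oc3c2)c(C=O)cc1OC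
F0 | step 5 | none | none
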